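**Retrosynthetic overview**

1. The C5 chloride is taken back to an anti-5,6-diol (chloride opens the derived acetoxonium ion at allylic C5 with inversion), and the diol is cut at C6–C7 into the finished oxocene half and the finished C1–C6 enyne half.
2. C6–C7 is made by a stereoconvergent decarboxylative chromium coupling: the C7-epimeric oxocene-2-carboxylic acid, as its N-acyloxyphthalimide, gives a C7 radical and then an alkyl–Cr(III) that adds to (2R,3Z)-2-(triethylsilyloxy)hex-3-en-5-ynal.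
3. Enabling feature: C7 is the ring carbon bonded to the ether oxygen of the eight-membered oxocene (O, C7–C13), so a radical or C–Cr bond there is stabilised and a carboxyl group is a traceless handle; C6 is a carbinol next to heteroatom-bearing C5, i.e. the carbonyl carbon of an α-oxygenated aldehyde under Felkin–Anh control.
4. Ring order: a temporary 4-chloro-5,6-dihydropyran-2-one (C8–C12, from (R)-2-hydroxybutanoate by chelation-controlled aldol) is formed first to fix the ring-cis C9=C10(Cl) bond and is then opened; the oxocene is closed next at C7–C8 by glycolate enolate alkylation, before the key step.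
5. The aldehyde half comes from (R)-solketal by a (Z)-selective Peterson enyne olefination.

Key step: step 17

Assumption: compounds 1, 2, 5, 16 and 18 are taken as commercial; locants C1–C15 follow the target chain (C1 = alkyne terminus, C15 = ethyl terminus).

**Route**

Step 1
Reactants: 1 methyl (2R)-2-hydroxybutanoate; 2 tert-butyl diazoacetate
Product: 3 methyl (2R)-2-(2-tert-butoxy-2-oxoethoxy)butanoate
Conditions: Rh2(OAc)4 (1 mol%), CH2Cl2, 25 °C, slow addition of 2
Reagents that add atoms: none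
Why: Rh(II)-carbenoid O–H insertion into the secondary alcohol is neutral, so the base-sensitive α-hydroxy ester centre (C13, R, from the chiral pool) should be carried over unchanged.

Step 2
Reactants: 3 methyl (2R)-2-(2-tert-butoxy-2-oxoethoxy)butanoate
Product: 4 tert-butyl 2-{[(2R)-1-oxobutan-2-yl]oxy}acetate
Conditions: DIBAL-H (1.05 equiv), CH2Cl2, −78 °C; MeOH, aq. Rochelle salt
Reagents that add atoms: none
Why: Partial DIBAL reduction of an ester: the α-alkoxy methyl ester should form a chelated tetrahedral aluminate much faster than the hindered tert-butyl ester and release the aldehyde only on work-up.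

Step 3
Reactants: 4 tert-butyl 2-{[(2R)-1-oxobutan-2-yl]oxy}acetate; 5 1-methoxy-1,3-bis(trimethylsilyloxy)buta-1,3-diene
Product: 6 methyl (5R,6R)-6-(2-tert-butoxy-2-oxoethoxy)-5-hydroxy-3-oxooctanoate
Conditions: TiCl4 (1.1 equiv), CH2Cl2, −78 °C; then 5; aq. NaHCO3
Reagents that add atoms: none
Why: Chelation-controlled vinylogous Mukaiyama aldol addition: TiCl4 ties the aldehyde oxygen to the α-ether oxygen and the dienolate should attack the face opposite the ethyl group, setting C12 (R, 12,13-syn).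

Step 4
Reactants: 6 methyl (5R,6R)-6-(2-tert-butoxy-2-oxoethoxy)-5-hydroxy-3-oxooctanoate
Product: 7 tert-butyl 2-{(1R)-1-[(2R)-4,6-dioxooxan-2-yl]propoxy}acetate (β-keto-δ-lactone, drawn as the diketo tautomer)
Conditions: K2CO3, MeOH, 25 °C; then 1 M HCl to pH 3
Reagents that add atoms: none
Why: Base-mediated lactonisation of a δ-hydroxy β-keto ester: the C12 hydroxyl should displace methoxide to give the six-membered ring that later locks the C9=C10 geometry, while the tert-butyl ester resists methanolysis.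

Step 5
Reactants: 7 tert-butyl 2-{(1R)-1-[(2R)-4,6-dioxooxan-2-yl]propoxy}acetate
Product: 8 tert-butyl 2-{(1R)-1-[(2R)-4-chloro-6-oxo-3,6-dihydro-2H-pyran-2-yl]propoxy}acetate
Conditions: (COCl)2, CH2Cl2, 0 → 25 °C
Reagents that add atoms: oxalyl chloride ClC(=O)C(Cl)=O
Why: Chlorodehydroxylation of a cyclic 1,3-dicarbonyl enol with oxalyl chloride (vinylogous acid chloride formation) should replace the C10 enol oxygen by chlorine and leave the lactone carbonyl (C8).

Step 6
Reactants: 8 tert-butyl 2-{(1R)-1-[(2R)-4-chloro-6-oxo-3,6-dihydro-2H-pyran-2-yl]propoxy}acetate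
Product: 10 tert-butyl 2-{[(3R,4R,6E)-6-chloro-4,8-dihydroxyoct-6-en-3-yl]oxy}acetate, via lactol 9 (not isolated)
Conditions: DIBAL-H (1.1 equiv), CH2Cl2, −78 °C; then MeOH, CeCl3·7H2O, NaBH4, −78 → 0 °C
Reagents that add atoms: none
Why: Lactone-to-lactol reduction followed by Luche 1,2-reduction of the ring-opened β-chloro enal should give the diol with C8 and C11 cis, as fixed by the lactone ring, without conjugate loss of chloride and without touching the tert-butyl ester.

Step 7
Reactants: 10 tert-butyl 2-{[(3R,4R,6E)-6-chloro-4,8-dihydroxyoct-6-en-3-yl]oxy}acetate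
Product: 11 tert-butyl 2-{[(3R,4R,6E)-6,8-dichloro-4-hydroxyoct-6-en-3-yl]oxy}acetate
Conditions: NCS, Me2S, CH2Cl2, −20 → 0 °C
Reagents that add atoms: N-chlorosuccinimide O=C1CCC(=O)N1Cl
Why: Corey–Kim chlorination: the chlorosulfonium reagent should convert only the primary allylic alcohol (C8) into the chloride, the saturated secondary alcohol being returned unchanged on work-up.

Step 8
Reactants: 11 tert-butyl 2-{[(3R,4R,6E)-6,8-dichloro-4-hydroxyoct-6-en-3-yl]oxy}acetate
Product: 12 tert-butyl 2-{[(3R,4S,6E)-4-bromo-6,8-dichlorooct-6-en-3-yl]oxy}acetate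
Conditions: CBr4, PPh3, CH2Cl2, 0 → 25 °C
Reagents that add atoms: tetrabromomethane BrC(Br)(Br)Br
Why: Appel bromination of the secondary alcohol should proceed by SN2 displacement of the alkoxyphosphonium by bromide with inversion, turning C12 from R (OH) into S (Br).

Step 9
Reactants: 12 tert-butyl 2-{[(3R,4S,6E)-4-bromo-6,8-dichlorooct-6-en-3-yl]oxy}acetate
Product: 13 tert-butyl (2RS,4E,7S,8R)-7-bromo-5-chloro-8-ethyl-3,6,7,8-tetrahydro-2H-oxocine-2-carboxylate (both C7 epimers)
Conditions: KHMDS, THF (0.01 M), −78 → −40 °C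
Reagents that add atoms: none
Why: Intramolecular alkylation of the glycolate ester enolate by the primary allylic chloride (8-exo-tet, helped by the ring-cis C9=C10 bond) should close the oxocene, and the configuration at C7 need not be controlled because it is erased in step 17.

Step 10
Reactants: 13 tert-butyl (2RS,4E,7S,8R)-7-bromo-5-chloro-8-ethyl-3,6,7,8-tetrahydro-2H-oxocine-2-carboxylate
Product: 14 (2RS,4E,7S,8R)-7-bromo-5-chloro-8-ethyl-3,6,7,8-tetrahydro-2H-oxocine-2-carboxylic acid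
Conditions: TFA, CH2Cl2, 0 → 25 °C
Reagents that add atoms: none
Why: Acid-induced E1 cleavage of the tert-butyl ester should free the carboxylic acid without touching the ether, the halides or the alkene.

Step 11
Reactants: 14 (2RS,4E,7S,8R)-7-bromo-5-chloro-8-ethyl-3,6,7,8-tetrahydro-2H-oxocine-2-carboxylic acid
Product: 15 1,3-dioxoisoindolin-2-yl (2RS,4E,7S,8R)-7-bromo-5-chloro-8-ethyl-3,6,7,8-tetrahydro-2H-oxocine-2-carboxylate
Conditions: N-hydroxyphthalimide, DIC, DMAP (cat.), CH2Cl2, 25 °C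
Reagents that add atoms: N-hydroxyphthalimide ON1C(=O)c2ccccc2C1=O
Why: Carbodiimide (Steglich-type) esterification should give the redox-active N-acyloxyphthalimide needed for single-electron decarboxylation.

Step 12
Reactants: 16 (R)-(2,2-dimethyl-1,3-dioxolan-4-yl)methanol
Product: 17 (S)-2,2-dimethyl-1,3-dioxolane-4-carbaldehyde
Conditions: (COCl)2, DMSO, CH2Cl2, −78 °C; Et3N, −78 → 0 °C
Reagents that add atoms: none
Why: Swern oxidation should give the aldehyde without epimerising the α-alkoxy stereocentre (the future C5).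

Step 13
Reactants: 17 (S)-2,2-dimethyl-1,3-dioxolane-4-carbaldehyde; 18 1,3-bis(triisopropylsilyl)prop-1-yne
Product: 19 (4R)-2,2-dimethyl-4-[(1Z)-4-(triisopropylsilyl)but-1-en-3-yn-1-yl]-1,3-dioxolane
Conditions: 18, n-BuLi, THF, −20 °C; then 17, −78 → 25 °C
Reagents that add atoms: none
Why: Peterson olefination with the lithiated 1,3-disilylpropyne: syn-elimination of the β-oxidosilane with the bulky triisopropylsilyl groups should give the (Z)-enyne selectively.

Step 14
Reactants: 19 (4R)-2,2-dimethyl-4-[(1Z)-4-(triisopropylsilyl)but-1-en-3-yn-1-yl]-1,3-dioxolane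
Product: 21 (2R,3Z)-hex-3-en-5-yne-1,2-diol, via terminal-alkyne acetonide 20 (not isolated)
Conditions: TBAF, THF, 0 °C; then 1 M HCl, MeOH, 25 °C
Reagents that add atoms: none
Why: Fluoride-induced C(sp)–Si cleavage followed by acid-catalysed acetal hydrolysis should give the diol, the volatile terminal alkyne acetonide being carried on in solution.

Step 15
Reactants: 21 (2R,3Z)-hex-3-en-5-yne-1,2-diol
Product: 22 (2R,3Z)-1,2-bis(triethylsilyloxy)hex-3-en-5-yne
Conditions: TESCl, imidazole, DMF, 0 → 25 °C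
Reagents that add atoms: chlorotriethylsilane CC[Si](Cl)(CC)CC
Why: Standard silylation of both hydroxyl groups with a silyl chloride and imidazole.

Step 16
Reactants: 22 (2R,3Z)-1,2-bis(triethylsilyloxy)hex-3-en-5-yne
Product: 23 (2R,3Z)-2-(triethylsilyloxy)hex-3-en-5-ynal
Conditions: (COCl)2, DMSO, CH2Cl2, −78 → −30 °C; Et3N, −78 → 0 °C; used at once
Reagents that add atoms: none
Why: Under Swern conditions activated DMSO should cleave and oxidise only the primary triethylsilyl ether (desilylative Swern oxidation), leaving the secondary allylic silyl ether in place.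

Step 17
Reactants: 15 1,3-dioxoisoindolin-2-yl (2RS,4E,7S,8R)-7-bromo-5-chloro-8-ethyl-3,6,7,8-tetrahydro-2H-oxocine-2-carboxylate; 23 (2R,3Z)-2-(triethylsilyloxy)hex-3-en-5-ynal
Product: 25 (1R,2R,3Z)-1-[(2R,4E,7S,8R)-7-bromo-5-chloro-8-ethyl-3,6,7,8-tetrahydro-2H-oxocin-2-yl]hex-3-en-5-yne-1,2-diol, via C5-O-triethylsilyl ether 24 (not isolated)
Conditions: CrCl2 (4 equiv), THF–DMF, 25 °C; then 1 M HCl, THF, 0 °C
Reagents that add atoms: none
Why: Proposed new method: Cr(II) transfers an electron to the N-acyloxyphthalimide of 15, CO2 is lost, and the planar α-alkoxy radical at C7 (stabilised by the ring oxygen) is trapped by a second Cr(II) to give an α-alkoxyalkyl–Cr(III) species that adds to aldehyde 23, so both C7 epimers of 15 converge on one intermediate. The closest known reaction types are the Cr(II)-mediated decarboxylative alkyl Nozaki–Hiyama–Kishi addition of redox-active esters to aldehydes and the samarium-Barbier coupling of anomeric sulfones with aldehydes. No ring is closed, since the oxocene is already in place. C7 should be set by the ring: the bulky C–Cr bond, and then the C–C bond formed from it with retention, should take the peripheral pseudo-equatorial position cis to the C13 substituent across the ether oxygen, giving the 2,8-cis oxocene (7R). C6 should be set by polar Felkin–Anh addition anti to the C5 silyloxy group of 23, which gives the 5,6-anti diol that the inverting chlorination in step 18 needs. The step needs reduction of the N–O ester only, in the presence of the C12 bromide, the C10 vinyl chloride and the terminal alkyne; this is secured because Cr(II) without Ni or Co does not react with unactivated alkyl bromides or vinyl chlorides and because no allylic chloride is yet present at C5.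

Step 18
Reactants: 25 (1R,2R,3Z)-1-[(2R,4E,7S,8R)-7-bromo-5-chloro-8-ethyl-3,6,7,8-tetrahydro-2H-oxocin-2-yl]hex-3-en-5-yne-1,2-diol
Product: 27 (1S,2S,3Z)-1-[(2R,4E,7S,8R)-7-bromo-5-chloro-8-ethyl-3,6,7,8-tetrahydro-2H-oxocin-2-yl]-2-chlorohex-3-en-5-yn-1-yl acetate, via cyclic orthoacetate 26 (not isolated)
Conditions: MeC(OMe)3, PPTS (cat.), CH2Cl2, 25 °C; evaporate; TMSCl, CH2Cl2, 0 → 25 °C
Reagents that add atoms: trimethyl orthoacetate CC(OC)(OC)OC; chlorotrimethylsilane C[Si](C)(C)Cl
Why: Cyclic orthoester formation and ionisation give a 2-methyl-1,3-dioxolan-2-ylium ion that chloride should open by SN2 at the allylic C5 (not at the hindered, β-oxygenated C6) with inversion, setting C5 (S) and leaving the C6 oxygen as its acetate.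

Step 19
Reactants: 27 (1S,2S,3Z)-1-[(2R,4E,7S,8R)-7-bromo-5-chloro-8-ethyl-3,6,7,8-tetrahydro-2H-oxocin-2-yl]-2-chlorohex-3-en-5-yn-1-yl acetate
Product: 28 (1S,2S,3Z)-1-[(2R,4E,7S,8R)-7-bromo-5-chloro-8-ethyl-3,6,7,8-tetrahydro-2H-oxocin-2-yl]-2-chlorohex-3-en-5-yn-1-ol
Conditions: DIBAL-H, CH2Cl2, −78 °C; aq. Rochelle salt
Reagents that add atoms: none
Why: Reductive ester cleavage with DIBAL at −78 °C avoids a free alkoxide that could close the chlorohydrin to an epoxide and should leave the halides and the enyne untouched.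

**Compound list**

1 | methyl (2R)-2-hydroxybutanoate | CC[C@@H](O)C(=O)OC | starting material
2 | tert-butyl diazoacetate | [N-]=[N+]=CC(=O)OC(C)(C)C | starting material
3 | methyl (2R)-2-(2-tert-butoxy-2-oxoethoxy)butanoate | COC(=O)[C@@H](CC)OCC(=O)OC(C)(C)C | intermediate
4 | tert-butyl 2-{[(2R)-1-oxobutan-2-yl]oxy}acetate | O=C[C@@H](CC)OCC(=O)OC(C)(C)C | intermediate
5 | 1-methoxy-1,3-bis(trimethylsilyloxy)buta-1,3-diene | COC(O[Si](C)(C)C)=CC(=C)O[Si](C)(C)C | starting material
6 | methyl (5R,6R)-6-(2-tert-butoxy-2-oxoethoxy)-5-hydroxy-3-oxooctanoate | COC(=O)CC(=O)C[C@@H](O)[C@@H](CC)OCC(=O)OC(C)(C)C | intermediate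
7 | tert-butyl 2-{(1R)-1-[(2R)-4,6-dioxooxan-2-yl]propoxy}acetate | O=C1CC(=O)C[C@H]([C@@H](CC)OCC(=O)OC(C)(C)C)O1 | intermediate
8 | tert-butyl 2-{(1R)-1-[(2R)-4-chloro-6-oxo-3,6-dihydro-2H-pyran-2-yl]propoxy}acetate | O=C1C=C(Cl)C[C@H]([C@@H](CC)OCC(=O)OC(C)(C)C)O1 | intermediate
9 | tert-butyl 2-{(1R)-1-[(2R)-4-chloro-6-hydroxy-3,6-dihydro-2H-pyran-2-yl]propoxy}acetate (lactol, both anomers) | OC1C=C(Cl)C[C@H]([C@@H](CC)OCC(=O)OC(C)(C)C)O1 | intermediate
10 | tert-butyl 2-{[(3R,4R,6E)-6-chloro-4,8-dihydroxyoct-6-en-3-yl]oxy}acetate | OC/C=C(/Cl)C[C@@H](O)[C@@H](CC)OCC(=O)OC(C)(C)C | intermediate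
11 | tert-butyl 2-{[(3R,4R,6E)-6,8-dichloro-4-hydroxyoct-6-en-3-yl]oxy}acetate | ClC/C=C(/Cl)C[C@@H](O)[C@@H](CC)OCC(=O)OC(C)(C)C | intermediate
12 | tert-butyl 2-{[(3R,4S,6E)-4-bromo-6,8-dichlorooct-6-en-3-yl]oxy}acetate | ClC/C=C(/Cl)C[C@H](Br)[C@@H](CC)OCC(=O)OC(C)(C)C | intermediate
13 | tert-butyl (2RS,4E,7S,8R)-7-bromo-5-chloro-8-ethyl-3,6,7,8-tetrahydro-2H-oxocine-2-carboxylate | CC(C)(C)OC(=O)C1C/C=C(/Cl)C[C@H](Br)[C@@H](CC)O1 | intermediate
14 | (2RS,4E,7S,8R)-7-bromo-5-chloro-8-ethyl-3,6,7,8-tetrahydro-2H-oxocine-2-carboxylic acid | OC(=O)C1C/C=C(/Cl)C[C@H](Br)[C@@H](CC)O1 | intermediate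
15 | 1,3-dioxoisoindolin-2-yl (2RS,4E,7S,8R)-7-bromo-5-chloro-8-ethyl-3,6,7,8-tetrahydro-2H-oxocine-2-carboxylate | O=C(ON1C(=O)c2ccccc2C1=O)C3C/C=C(/Cl)C[C@H](Br)[C@@H](CC)O3 | intermediate
16 | (R)-(2,2-dimethyl-1,3-dioxolan-4-yl)methanol | OC[C@@H]1COC(C)(C)O1 | starting material
17 | (S)-2,2-dimethyl-1,3-dioxolane-4-carbaldehyde | O=C[C@@H]1COC(C)(C)O1 | intermediate
18 | 1,3-bis(triisopropylsilyl)prop-1-yne | CC(C)[Si](C(C)C)(C(C)C)CC#C[Si](C(C)C)(C(C)C)C(C)C | starting material
19 | (4R)-2,2-dimethyl-4-[(1Z)-4-(triisopropylsilyl)but-1-en-3-yn-1-yl]-1,3-dioxolane | CC(C)[Si](C(C)C)(C(C)C)C#C/C=C\[C@@H]1COC(C)(C)O1 | intermediate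
20 | (4R)-4-[(1Z)-but-1-en-3-yn-1-yl]-2,2-dimethyl-1,3-dioxolane | C#C/C=C\[C@@H]1COC(C)(C)O1 | intermediate
21 | (2R,3Z)-hex-3-en-5-yne-1,2-diol | C#C/C=C\[C@@H](O)CO | intermediate
22 | (2R,3Z)-1,2-bis(triethylsilyloxy)hex-3-en-5-yne | C#C/C=C\[C@@H](O[Si](CC)(CC)CC)CO[Si](CC)(CC)CC | intermediate
23 | (2R,3Z)-2-(triethylsilyloxy)hex-3-en-5-ynal | C#C/C=C\[C@@H](O[Si](CC)(CC)CC)C=O | intermediate
24 | (1S,2R,3Z)-1-[(2R,4E,7S,8R)-7-bromo-5-chloro-8-ethyl-3,6,7,8-tetrahydro-2H-oxocin-2-yl]-2-(triethylsilyloxy)hex-3-en-5-yn-1-ol (present in the flask as its chromium(III) alkoxide) | C#C/C=C\[C@@H](O[Si](CC)(CC)CC)[C@@H](O)[C@H]1C/C=C(/Cl)C[C@H](Br)[C@@H](CC)O1 | intermediate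
25 | (1R,2R,3Z)-1-[(2R,4E,7S,8R)-7-bromo-5-chloro-8-ethyl-3,6,7,8-tetrahydro-2H-oxocin-2-yl]hex-3-en-5-yne-1,2-diol | C#C/C=C\[C@@H](O)[C@@H](O)[C@H]1C/C=C(/Cl)C[C@H](Br)[C@@H](CC)O1 | intermediate
26 | cyclic orthoacetate of 25 (2-methoxy-2-methyl-1,3-dioxolane across O5 and O6, both epimers at the orthoester carbon) | C#C/C=C\[C@H]1OC(C)(OC)O[C@H]1[C@H]2C/C=C(/Cl)C[C@H](Br)[C@@H](CC)O2 | intermediate
27 | (1S,2S,3Z)-1-[(2R,4E,7S,8R)-7-bromo-5-chloro-8-ethyl-3,6,7,8-tetrahydro-2H-oxocin-2-yl]-2-chlorohex-3-en-5-yn-1-yl acetate | C#C/C=C\[C@H](Cl)[C@@H](OC(C)=O)[C@H]1C/C=C(/Cl)C[C@H](Br)[C@@H](CC)O1 | intermediate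
28 | (1S,2S,3Z)-1-[(2R,4E,7S,8R)-7-bromo-5-chloro-8-ethyl-3,6,7,8-tetrahydro-2H-oxocin-2-yl]-2-chlorohex-3-en-5-yn-1-ol | C#C/C=C\[C@H](Cl)[C@@H](O)[C@H]1C/C=C(/Cl)C[C@H](Br)[C@@H](CC)O1 | target

**Step count and risks**

Total step count: 19. Longest linear sequence: 14 steps (steps 1–11, then 17, 18, 19).

Steps most likely to fail:

1. Step 17 (Proposed new method). The C7 radical may abstract hydrogen or dimerise before Cr(II) traps it, the facial selectivity at C7 on the flexible eight-membered ring may be poor, and Felkin control at C6 may erode. Fallback with known chemistry, setting out from 14: oxidative decarboxylation with Pb(OAc)4 should give the anomeric acetate (2RS,4E,7S,8R)-7-bromo-5-chloro-8-ethyl-3,6,7,8-tetrahydro-2H-oxocin-2-yl acetate F1. Lewis-acid exchange with 2-mercaptopyridine (BF3·OEt2) should give the 2-pyridyl thioacetal F2, and oxidation with mCPBA the 2-pyridyl sulfone F3. A samarium-Barbier coupling of F3 with 23 (SmI2, THF), the established way to join an ether α-carbon to an aldehyde carbon, should then give 24 and, after the same acid work-up, rejoin the route at 25.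

2. Step 18. The allylic acetoxonium ion or the allylic chloride may ionise (SN1 or SN2′ pathways), with loss of configuration at C5 or of the (Z)-geometry, or chloride may attack C6. Fallback, setting out from 24 (isolated by a neutral work-up in step 17): silylation of the C6 hydroxyl (TBSOTf, 2,6-lutidine) should give the bis-silyl ether F4. Selective removal of the triethylsilyl group (PPTS, MeOH) should give the C5 alcohol F5. Appel chlorination (Ph3P, CCl4), a direct SN2 displacement with inversion and without a participating acyloxy neighbour, should give the C5 chloride F6. HF·pyridine should then remove the silyl ether and rejoin the route at 28.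

3. Step 9. Base-induced loss of HBr from C12, or attack at the chlorine-bearing alkene terminus, may compete with the eight-membered ring closure. Fallback, setting out from 11: protection of the C12 hydroxyl (TBSOTf, 2,6-lutidine) should give the silyl ether F7. The same enolate alkylation (KHMDS, THF) should give the silyloxy oxocene ester F8, and HF·pyridine the ring alcohol F9. Bromination on the ring with inversion (CBr4, P(n-Oct)3, toluene, 70 °C) should then rejoin the route at 13.

Further compounds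
F1 | step 17 | (2RS,4E,7S,8R)-7-bromo-5-chloro-8-ethyl-3,6,7,8-tetrahydro-2H-oxocin-2-yl acetate | CC(=O)OC1C/C=C(/Cl)C[C@H](Br)[C@@H](CC)O1
F2 | step 17 | 2-{[(2RS,4E,7S,8R)-7-bromo-5-chloro-8-ethyl-3,6,7,8-tetrahydro-2H-oxocin-2-yl]sulfanyl}pyridine | c1ccc(SC2C/C=C(/Cl)C[C@H](Br)[C@@H](CC)O2)nc1
F3 | step 17 | 2-{[(2RS,4E,7S,8R)-7-bromo-5-chloro-8-ethyl-3,6,7,8-tetrahydro-2H-oxocin-2-yl]sulfonyl}pyridine | O=S(=O)(c1ccccn1)C2C/C=C(/Cl)C[C@H](Br)[C@@H](CC)O2
F4 | step 18 | C6-O-tert-butyldimethylsilyl, C5-O-triethylsilyl ether of 25 | C#C/C=C\[C@@H](O[Si](CC)(CC)CC)[C@@H](O[Si](C)(C)C(C)(C)C)[C@H]1C/C=C(/Cl)C[C@H](Br)[C@@H](CC)O1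
F5 | step 18 | C6-O-tert-butyldimethylsilyl ether of 25 (free C5 hydroxyl) | C#C/C=C\[C@@H](O)[C@@H](O[Si](C)(C)C(C)(C)C)[C@H]1C/C=C(/Cl)C[C@H](Br)[C@@H](CC)O1
F6 | step 18 | C6-O-tert-butyldimethylsilyl ether of 28 | C#C/C=C\[C@H](Cl)[C@@H](O[Si](C)(C)C(C)(C)C)[C@H]1C/C=C(/Cl)C[C@H](Br)[C@@H](CC)O1
F7 | step 9 | tert-butyl 2-{[(3R,4R,6E)-4-(tert-butyldimethylsilyloxy)-6,8-dichlorooct-6-en-3-yl]oxy}acetate | ClC/C=C(/Cl)C[C@@H](O[Si](C)(C)C(C)(C)C)[C@@H](CC)OCC(=O)OC(C)(C)C
F8 | step 9 | tert-butyl (2RS,4E,7R,8R)-7-(tert-butyldimethylsilyloxy)-5-chloro-8-ethyl-3,6,7,8-tetrahydro-2H-oxocine-2-carboxylate | CC(C)(C)OC(=O)C1C/C=C(/Cl)C[C@@H](O[Si](C)(C)C(C)(C)C)[C@@H](CC)O1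
F9 | step 9 | tert-butyl (2RS,4E,7R,8R)-5-chloro-8-ethyl-7-hydroxy-3,6,7,8-tetrahydro-2H-oxocine-2-carboxylate | CC(C)(C)OC(=O)C1C/C=C(/Cl)C[C@@H](O)[C@@H](CC)O1
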